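**Ret­ro­syn­thet­ic overview**

1. Locants (lignan numbering): C7/C8/C9 are the ArCH, ring-fusion CH and CH2O carbons of the guaiacyl half; C7'/C8'/C9' are those of the syringyl half (C8' carries OH). Ring 1 is O–C7–C8–C8'–C9'; ring 2 is O–C7'–C8'–C8–C9.
2. Target ⇐ hydrogenolysis of its di-O-benzyl ether ⇐ lactone-to-ether reduction at C9' of a cis-fused 8'-hydroxy furofuranone.
3. Ring 2 ⇐ intramolecular opening of a C7'/C8' spiro-epoxide by the C9 hydroxyl; the epoxide ⇐ E-arylidene lactone ⇐ intermolecular aldol condensation of a γ-aryl butyrolactone enolate with O-benzylsyringaldehyde (C7'–C8' bond).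
4. Ring 1 (as a γ-lactone) and the C7–C8 bond ⇐ Evans syn-aldol of a succinate-derived N-acyl oxazolidinone with O-benzylvanillin, then lactonisation.
5. Ring order: ring 1 lactone first, ring 2 oxolane second, C9' carbonyl removed last.

Assumption: the four numbered starting materials are bought as such, and dimethyldioxirane is used as a pre-made acetone solution.

**Route**

Step 1
Reactants: 1 syringaldehyde (4-hydroxy-3,5-dimethoxybenzaldehyde)
Product: 2 4-(benzyloxy)-3,5-dimethoxybenzaldehyde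
Conditions: BnBr, K2CO3, DMF, 60 °C
Reagents that add atoms: benzyl bromide BrCc1ccccc1
Why: Williamson ether synthesis (phenoxide SN2 on benzyl bromide); no stereocentre is involved.

Step 2
Reactants: 3 (4S)-4-benzyl-1,3-oxazolidin-2-one; 4 methyl 4-chloro-4-oxobutanoate
Product: 5 methyl 4-[(4S)-4-benzyl-2-oxo-1,3-oxazolidin-3-yl]-4-oxobutanoate
Conditions: n-BuLi, THF, −78 °C; then 4, −78 → 0 °C
Reagents that add atoms: none
Why: N-acylation of the lithiated Evans auxiliary by the acid chloride, which is far more electrophilic than the methyl ester; the auxiliary stereocentre is untouched.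

Step 3
Reactants: 5 methyl 4-[(4S)-4-benzyl-2-oxo-1,3-oxazolidin-3-yl]-4-oxobutanoate; 6 4-(benzyloxy)-3-methoxybenzaldehyde
Product: 8 (4S)-4-benzyl-3-{[(2S,3S)-2-[4-(benzyloxy)-3-methoxyphenyl]-5-oxooxolan-3-yl]carbonyl}-1,3-oxazolidin-2-one, via syn-aldol adduct 7 (not isolated)
Conditions: Bu2BOTf, i-Pr2NEt, CH2Cl2, 0 °C; 6, −78 → 0 °C; pH 7 buffer, MeOH, H2O2, 0 °C; then CSA (cat.), CH2Cl2, rt
Reagents that add atoms: none
Why: Evans syn-aldol through the Z boron enolate in a Zimmerman–Traxler chair sets C8 and C7 (the aldehyde adds to the enolate face away from the auxiliary benzyl group), and the γ-hydroxy ester then lactonises to ring 1 with aryl and acyl groups trans.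

Step 4
Reactants: 8 (4S)-4-benzyl-3-{[(2S,3S)-2-[4-(benzyloxy)-3-methoxyphenyl]-5-oxooxolan-3-yl]carbonyl}-1,3-oxazolidin-2-one
Product: 10 (2S,3S)-2-[4-(benzyloxy)-3-methoxyphenyl]-5-oxooxolane-3-carboxylic acid, via peroxy acid 9 (not isolated)
Conditions: LiOH, H2O2, THF/H2O (3:1), 0 °C; then aq. Na2SO3; HCl to pH 2
Reagents that add atoms: hydrogen peroxide OO
Why: Evans hydroperoxide hydrolysis cleaves the exocyclic imide carbonyl selectively without epimerising C8, and acidification recloses any lactone opened by hydroxide.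

Step 5
Reactants: 10 (2S,3S)-2-[4-(benzyloxy)-3-methoxyphenyl]-5-oxooxolane-3-carboxylic acid
Product: 11 (4R,5S)-5-[4-(benzyloxy)-3-methoxyphenyl]-4-(hydroxymethyl)oxolan-2-one
Conditions: BH3·SMe2, THF, 0 °C → rt; then H2O
Reagents that add atoms: none
Why: Chemoselective borane reduction of the carboxylic acid (through the acyloxyborane) in the presence of the lactone; no stereocentre is touched.

Step 6
Reactants: 11 (4R,5S)-5-[4-(benzyloxy)-3-methoxyphenyl]-4-(hydroxymethyl)oxolan-2-one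
Product: 12 (4R,5S)-5-[4-(benzyloxy)-3-methoxyphenyl]-4-({[tert-butyl(dimethyl)silyl]oxy}methyl)oxolan-2-one
Conditions: TBSCl, imidazole, DMF, rt
Reagents that add atoms: tert-butyldimethylsilyl chloride CC(C)(C)[Si](C)(C)Cl
Why: Standard silylation of the primary alcohol, which masks the C9 hydroxyl during enolate chemistry and later shields one alkene face.

Step 7
Reactants: 12 (4R,5S)-5-[4-(benzyloxy)-3-methoxyphenyl]-4-({[tert-butyl(dimethyl)silyl]oxy}methyl)oxolan-2-one; 2 4-(benzyloxy)-3,5-dimethoxybenzaldehyde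
Product: 13 (3R,4R,5S)-5-[4-(benzyloxy)-3-methoxyphenyl]-3-{[4-(benzyloxy)-3,5-dimethoxyphenyl](hydroxy)methyl}-4-({[tert-butyl(dimethyl)silyl]oxy}methyl)oxolan-2-one (both carbinol epimers)
Conditions: LiN(i-Pr)2, THF, −78 °C; then 2, −78 °C; AcOH quench at −78 °C
Reagents that add atoms: none
Why: Intermolecular aldol addition of the lactone lithium enolate to the aldehyde forms the C8'–C7' bond (mainly trans to the CH2OTBS group), and both new centres are erased in step 8 so their ratio does not matter.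

Step 8
Reactants: 13 (3R,4R,5S)-5-[4-(benzyloxy)-3-methoxyphenyl]-3-{[4-(benzyloxy)-3,5-dimethoxyphenyl](hydroxy)methyl}-4-({[tert-butyl(dimethyl)silyl]oxy}methyl)oxolan-2-one
Product: 15 (3E,4R,5S)-5-[4-(benzyloxy)-3-methoxyphenyl]-3-[4-(benzyloxy)-3,5-dimethoxybenzylidene]-4-({[tert-butyl(dimethyl)silyl]oxy}methyl)oxolan-2-one, via benzylic mesylate 14 (not isolated)
Conditions: MsCl, Et3N, CH2Cl2, 0 °C; then DBU, rt
Reagents that add atoms: methanesulfonyl chloride CS(Cl)(=O)=O (its atoms stay in 14 only)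
Why: Mesylation followed by E1cB elimination completes the aldol condensation and gives the conjugated arylidene lactone as the thermodynamically preferred E isomer.

Step 9
Reactants: 15 (3E,4R,5S)-5-[4-(benzyloxy)-3-methoxyphenyl]-3-[4-(benzyloxy)-3,5-dimethoxybenzylidene]-4-({[tert-butyl(dimethyl)silyl]oxy}methyl)oxolan-2-one
Product: 16 (2S,3R,6S,7R)-6-[4-(benzyloxy)-3-methoxyphenyl]-2-[4-(benzyloxy)-3,5-dimethoxyphenyl]-7-({[tert-butyl(dimethyl)silyl]oxy}methyl)-1,5-dioxaspiro[2.4]heptan-4-one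
Conditions: dimethyldioxirane (acetone solution, 3 equiv), CH2Cl2, 0 °C → rt
Reagents that add atoms: dimethyldioxirane CC1(C)OO1
Why: Electrophilic dioxirane epoxidation occurs on the lactone face anti to the adjacent CH2OTBS group (held pseudo-axial by allylic strain with the aryl group), which sets C8' and, by syn addition to the E alkene, a provisional C7' centre.

Step 10
Reactants: 16 (2S,3R,6S,7R)-6-[4-(benzyloxy)-3-methoxyphenyl]-2-[4-(benzyloxy)-3,5-dimethoxyphenyl]-7-({[tert-butyl(dimethyl)silyl]oxy}methyl)-1,5-dioxaspiro[2.4]heptan-4-one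
Product: 18 (3S,3aR,6R,6aR)-3-[4-(benzyloxy)-3-methoxyphenyl]-6-[4-(benzyloxy)-3,5-dimethoxyphenyl]-6a-hydroxytetrahydro-1H,3H-furo[3,4-c]furan-1-one, via hydroxy epoxide 17 (not isolated)
Conditions: Bu4NF, AcOH, THF, 0 °C → rt; then CSA (cat.), CH2Cl2, 0 °C
Reagents that add atoms: none
Why: After buffered desilylation the C9 hydroxyl, which sits on the face opposite the epoxide oxygen, opens the benzylic epoxide carbon C7' with inversion in an acid-catalysed intramolecular epoxide opening, closing ring 2 with the syringyl group exo and leaving the C8' hydroxyl at the cis ring fusion.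

Step 11
Reactants: 18 (3S,3aR,6R,6aR)-3-[4-(benzyloxy)-3-methoxyphenyl]-6-[4-(benzyloxy)-3,5-dimethoxyphenyl]-6a-hydroxytetrahydro-1H,3H-furo[3,4-c]furan-1-one
Product: 19 (3S,3aR,6R,6aR)-3-[4-(benzyloxy)-3-methoxyphenyl]-6-[4-(benzyloxy)-3,5-dimethoxyphenyl]tetrahydro-1H,3H-furo[3,4-c]furan-1,6a-diol (both anomers at C1)
Conditions: i-Bu2AlH (2.5 equiv), CH2Cl2, −78 °C; then aq. potassium sodium tartrate
Reagents that add atoms: none
Why: Partial hydride reduction of the lactone stops at the chelated aluminium hemiacetal at −78 °C and gives the lactol; the four ring stereocentres are untouched and the anomeric centre is removed in step 12.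

Step 12
Reactants: 19 (3S,3aR,6R,6aR)-3-[4-(benzyloxy)-3-methoxyphenyl]-6-[4-(benzyloxy)-3,5-dimethoxyphenyl]tetrahydro-1H,3H-furo[3,4-c]furan-1,6a-diol
Product: 20 (3R,3aS,6S,6aR)-3-[4-(benzyloxy)-3,5-dimethoxyphenyl]-6-[4-(benzyloxy)-3-methoxyphenyl]tetrahydro-1H,3H-furo[3,4-c]furan-3a-ol (4,4'-di-O-benzylfraxiresinol)
Conditions: Et3SiH, BF3·OEt2, CH2Cl2, −78 → −40 °C
Reagents that add atoms: none
Why: Ionic hydrogenation: the lactol ionises to the ring 1 oxocarbenium ion, which the silane reduces at C9' (not stereogenic in the product), while the low temperature keeps the benzylic C–O bonds from ionising.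

Step 13
Reactants: 20 (3R,3aS,6S,6aR)-3-[4-(benzyloxy)-3,5-dimethoxyphenyl]-6-[4-(benzyloxy)-3-methoxyphenyl]tetrahydro-1H,3H-furo[3,4-c]furan-3a-ol
Product: 21 fraxiresinol, (3R,3aS,6S,6aR)-3-(4-hydroxy-3,5-dimethoxyphenyl)-6-(4-hydroxy-3-methoxyphenyl)tetrahydro-1H,3H-furo[3,4-c]furan-3a-ol
Conditions: H2 (1 atm), 10% Pd/C, EtOAc/MeOH, rt, stopped at full conversion
Reagents that add atoms: none
Why: Catalytic hydrogenolysis cleaves the two aryl benzyl ethers much faster than the ring benzylic C–O bonds, so all four stereocentres survive.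

**Compound list**

1 | syringaldehyde (4-hydroxy-3,5-dimethoxybenzaldehyde) | COc1cc(C=O)cc(OC)c1O | starting material
2 | 4-(benzyloxy)-3,5-dimethoxybenzaldehyde | COc1cc(C=O)cc(OC)c1OCc1ccccc1 | intermediate
3 | (4S)-4-benzyl-1,3-oxazolidin-2-one | O=C1N[C@@H](Cc2ccccc2)CO1 | starting material
4 | methyl 4-chloro-4-oxobutanoate | COC(=O)CCC(Cl)=O | starting material
5 | methyl 4-[(4S)-4-benzyl-2-oxo-1,3-oxazolidin-3-yl]-4-oxobutanoate | COC(=O)CCC(=O)N1[C@@H](Cc2ccccc2)COC1=O | intermediate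
6 | 4-(benzyloxy)-3-methoxybenzaldehyde | COc1cc(C=O)ccc1OCc1ccccc1 | starting material
7 | methyl (3S)-3-{(S)-[4-(benzyloxy)-3-methoxyphenyl](hydroxy)methyl}-4-[(4S)-4-benzyl-2-oxo-1,3-oxazolidin-3-yl]-4-oxobutanoate (syn-aldol adduct) | COC(=O)C[C@@H]([C@H](O)c1ccc(OCc2ccccc2)c(OC)c1)C(=O)N1[C@@H](Cc2ccccc2)COC1=O | intermediate
8 | (4S)-4-benzyl-3-{[(2S,3S)-2-[4-(benzyloxy)-3-methoxyphenyl]-5-oxooxolan-3-yl]carbonyl}-1,3-oxazolidin-2-one | COc1cc([C@H]2OC(=O)C[C@@H]2C(=O)N2[C@@H](Cc3ccccc3)COC2=O)ccc1OCc1ccccc1 | intermediate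
9 | (2S,3S)-2-[4-(benzyloxy)-3-methoxyphenyl]-5-oxooxolane-3-carboperoxoic acid | COc1cc([C@H]2OC(=O)C[C@@H]2C(=O)OO)ccc1OCc1ccccc1 | intermediate
10 | (2S,3S)-2-[4-(benzyloxy)-3-methoxyphenyl]-5-oxooxolane-3-carboxylic acid | COc1cc([C@H]2OC(=O)C[C@@H]2C(O)=O)ccc1OCc1ccccc1 | intermediate
11 | (4R,5S)-5-[4-(benzyloxy)-3-methoxyphenyl]-4-(hydroxymethyl)oxolan-2-one | COc1cc([C@H]2OC(=O)C[C@@H]2CO)ccc1OCc1ccccc1 | intermediate
12 | (4R,5S)-5-[4-(benzyloxy)-3-methoxyphenyl]-4-({[tert-butyl(dimethyl)silyl]oxy}methyl)oxolan-2-one | COc1cc([C@H]2OC(=O)C[C@@H]2CO[Si](C)(C)C(C)(C)C)ccc1OCc1ccccc1 | intermediate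
13 | (3R,4R,5S)-5-[4-(benzyloxy)-3-methoxyphenyl]-3-{[4-(benzyloxy)-3,5-dimethoxyphenyl](hydroxy)methyl}-4-({[tert-butyl(dimethyl)silyl]oxy}methyl)oxolan-2-one (both carbinol epimers) | COc1cc([C@H]2OC(=O)[C@@H](C(O)c3cc(OC)c(OCc4ccccc4)c(OC)c3)[C@@H]2CO[Si](C)(C)C(C)(C)C)ccc1OCc1ccccc1 | intermediate
14 | methanesulfonate of 13 at the benzylic carbinol (both epimers) | COc1cc([C@H]2OC(=O)[C@@H](C(OS(C)(=O)=O)c3cc(OC)c(OCc4ccccc4)c(OC)c3)[C@@H]2CO[Si](C)(C)C(C)(C)C)ccc1OCc1ccccc1 | intermediate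
15 | (3E,4R,5S)-5-[4-(benzyloxy)-3-methoxyphenyl]-3-[4-(benzyloxy)-3,5-dimethoxybenzylidene]-4-({[tert-butyl(dimethyl)silyl]oxy}methyl)oxolan-2-one | COc1cc([C@H]2OC(=O)/C(=C/c3cc(OC)c(OCc4ccccc4)c(OC)c3)[C@@H]2CO[Si](C)(C)C(C)(C)C)ccc1OCc1ccccc1 | intermediate
16 | (2S,3R,6S,7R)-6-[4-(benzyloxy)-3-methoxyphenyl]-2-[4-(benzyloxy)-3,5-dimethoxyphenyl]-7-({[tert-butyl(dimethyl)silyl]oxy}methyl)-1,5-dioxaspiro[2.4]heptan-4-one | COc1cc([C@H]2OC(=O)[C@@]4(O[C@H]4c3cc(OC)c(OCc5ccccc5)c(OC)c3)[C@@H]2CO[Si](C)(C)C(C)(C)C)ccc1OCc1ccccc1 | intermediate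
17 | (2S,3R,6S,7R)-6-[4-(benzyloxy)-3-methoxyphenyl]-2-[4-(benzyloxy)-3,5-dimethoxyphenyl]-7-(hydroxymethyl)-1,5-dioxaspiro[2.4]heptan-4-one | COc1cc([C@H]2OC(=O)[C@@]4(O[C@H]4c3cc(OC)c(OCc5ccccc5)c(OC)c3)[C@@H]2CO)ccc1OCc1ccccc1 | intermediate
18 | (3S,3aR,6R,6aR)-3-[4-(benzyloxy)-3-methoxyphenyl]-6-[4-(benzyloxy)-3,5-dimethoxyphenyl]-6a-hydroxytetrahydro-1H,3H-furo[3,4-c]furan-1-one | COc1cc([C@H]2OC(=O)[C@]3(O)[C@@H](c4cc(OC)c(OCc5ccccc5)c(OC)c4)OC[C@H]23)ccc1OCc1ccccc1 | intermediate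
19 | (3S,3aR,6R,6aR)-3-[4-(benzyloxy)-3-methoxyphenyl]-6-[4-(benzyloxy)-3,5-dimethoxyphenyl]tetrahydro-1H,3H-furo[3,4-c]furan-1,6a-diol (both anomers at C1) | COc1cc([C@H]2OC(O)[C@]3(O)[C@@H](c4cc(OC)c(OCc5ccccc5)c(OC)c4)OC[C@H]23)ccc1OCc1ccccc1 | intermediate
20 | (3R,3aS,6S,6aR)-3-[4-(benzyloxy)-3,5-dimethoxyphenyl]-6-[4-(benzyloxy)-3-methoxyphenyl]tetrahydro-1H,3H-furo[3,4-c]furan-3a-ol | COc1cc([C@H]2OC[C@]3(O)[C@@H](c4cc(OC)c(OCc5ccccc5)c(OC)c4)OC[C@H]23)ccc1OCc1ccccc1 | intermediate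
21 | fraxiresinol, (3R,3aS,6S,6aR)-3-(4-hydroxy-3,5-dimethoxyphenyl)-6-(4-hydroxy-3-methoxyphenyl)tetrahydro-1H,3H-furo[3,4-c]furan-3a-ol | COc1cc([C@H]2OC[C@]3(O)[C@@H](c4cc(OC)c(O)c(OC)c4)OC[C@H]23)ccc1O | target

**Step count and risks**

Total steps: 13. Longest linear sequence: 12 steps (steps 2 to 13, from 3 and 4 to 21); step 1 is a one-step side branch that joins at step 7.

The three steps most likely to fail:

Step 9. The alkene is trisubstituted, hindered and conjugated to the lactone, so the dioxirane may react slowly, and the facial selectivity rests on one adjacent substituent. The fallback sets out from 15 and comes back at 18. Syn-dihydroxylation of 15 with OsO4 (cat.), NMO and citric acid in acetone/water attacks the same face and gives the 7',8'-diol F1. MsCl and Et3N at −20 °C then sulfonylate only the secondary benzylic hydroxyl, giving the benzylic monomesylate F2. Bu4NF/AcOH frees the C9 hydroxyl, and warming with 2,6-lutidine lets it displace the mesylate with inversion at C7', closing ring 2 to give 18.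

Step 10. The free hydroxy epoxide 17 may translactonise or undergo an acyl shift before the ring closes. The fallback sets out from 16 and comes back at 18. Compound 16 itself is treated with Sc(OTf)3 (cat.) in CH2Cl2 at −40 °C, so the silyl ether oxygen opens the benzylic epoxide carbon directly and the silyl group passes to the new tertiary alkoxide. This gives the 8'-O-silyl furofuranone F3 without any free alcohol next to the lactone, and Bu4NF then gives 18.

Step 12. BF3 may open ring 1 at the benzylic C7–O bond (epimerisation or over-reduction), and the neighbouring tertiary hydroxyl slows oxocarbenium formation. The fallback sets out from 18 and comes back at 20, bypassing 19. LiAlH4 in THF at 0 °C reduces the lactone to the ring 2 triol F4. CSA (cat.) in CH2Cl2 then ionises the benzylic alcohol at C7, and the C9' hydroxyl captures the cation with the aryl group exo (stereoconvergent cyclodehydration) to give 20.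

Further compounds
F1 | step 9 | (3R,4R,5S)-5-[4-(benzyloxy)-3-methoxyphenyl]-3-{(S)-[4-(benzyloxy)-3,5-dimethoxyphenyl](hydroxy)methyl}-4-({[tert-butyl(dimethyl)silyl]oxy}methyl)-3-hydroxyoxolan-2-one | COc1cc([C@H]2OC(=O)[C@](O)([C@@H](O)c3cc(OC)c(OCc4ccccc4)c(OC)c3)[C@@H]2CO[Si](C)(C)C(C)(C)C)ccc1OCc1ccccc1
F2 | step 9 | (S)-[4-(benzyloxy)-3,5-dimethoxyphenyl][(3R,4R,5S)-5-[4-(benzyloxy)-3-methoxyphenyl]-4-({[tert-butyl(dimethyl)silyl]oxy}methyl)-3-hydroxy-2-oxooxolan-3-yl]methyl methanesulfonate | COc1cc([C@H]2OC(=O)[C@](O)([C@@H](OS(C)(=O)=O)c3cc(OC)c(OCc4ccccc4)c(OC)c3)[C@@H]2CO[Si](C)(C)C(C)(C)C)ccc1OCc1ccccc1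
F3 | step 10 | (3S,3aR,6R,6aR)-3-[4-(benzyloxy)-3-methoxyphenyl]-6-[4-(benzyloxy)-3,5-dimethoxyphenyl]-6a-{[tert-butyl(dimethyl)silyl]oxy}tetrahydro-1H,3H-furo[3,4-c]furan-1-one | COc1cc([C@H]2OC(=O)[C@]3(O[Si](C)(C)C(C)(C)C)[C@@H](c4cc(OC)c(OCc5ccccc5)c(OC)c4)OC[C@H]23)ccc1OCc1ccccc1
F4 | step 12 | (2R,3S,4R)-2-[4-(benzyloxy)-3,5-dimethoxyphenyl]-4-{(S)-[4-(benzyloxy)-3-methoxyphenyl](hydroxy)methyl}-3-(hydroxymethyl)oxolan-3-ol | COc1cc([C@@H](O)[C@H]2CO[C@H](c3cc(OC)c(OCc4ccccc4)c(OC)c3)[C@@]2(O)CO)ccc1OCc1ccccc1
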